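A minute says little about a flask until it is set against the time that flask itself needs, so I counted each run in half-times.

all flasks: substrate 0.20 mM
- eta: partner 0.25 mM; reagent 0.24 mM; temperature 44 °C; run made earlier
- theta: partner 1 mM; reagent 0.24 mM; temperature 85 °C; run made earlier
- beta: partner 0.50 mM; reagent 0.12 mM; temperature 44 °C; run made earlier
- larch: partner 0.500 mM; reagent 0.240 mM; temperature 75 °C; time 8.0 min
- ash: partner 0.500 mM; reagent 0.240 mM; temperature 100 °C; time 8.0 min
- alder: partner 0.500 mM; reagent 0.240 mM; temperature 25 °C; time 8.0 min
- cedar: partner 0.500 mM; reagent 0.240 mM; temperature 50 °C; time 8.0 min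

| run | time / min | target / % | substrate / % |
|---|---|---|---|
| eta | 2.00 | 13.2 | 20.2 |
| eta | 3.00 | 18.4 | 16.9 |
| eta | 6.00 | 24.4 | 12.0 |
| eta | 12.0 | 30.4 | 11.2 |
| eta | 25.0 | 29.8 | 9.7 |
| theta | 0.250 | 13.1 | 22.8 |
| theta | 0.417 | 17.7 | 17.3 |
| theta | 0.833 | 24.9 | 15.9 |
| theta | 1.50 | 31.8 | 13.6 |
| theta | 3.00 | 31.9 | 13.6 |
| beta | 2.00 | 6.1 | 63.4 |
| beta | 3.00 | 8.8 | 64.5 |
| beta | 6.00 | 13.9 | 61.3 |
| beta | 12.0 | 19.5 | 61.8 |
| beta | 25.0 | 21.6 | 61.1 |

(each reading ± 1 percentage point)

- which flask leads in amount of target, in percent of the substrate charged ("all alike" within 1.5 percentage points) (larch / ash / alder / cedar / all alike)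
- how much target is there at the end, in percent of the substrate charged: larch
- how much target is there at the end, in percent of the substrate charged: ash
- how much target is there at the end, in percent of the substrate charged: alder
- how much target is there at the end, in percent of the substrate charged: cedar



Reading straight between neighbouring points, I found that target reached half of its last reading after 2.33 min in the eta run and after 0.353 min in the theta run. Theta also held partner at 1 mM against 0.25 mM, but I took the whole gap as temperature, which means the pace doubling every 15.1 K. Dividing the run time by the half-time scaled to the flask's temperature gives the number of half-times in the run, a reduced time in the usual term, and for cedar I reckoned 4.53. I read that count as an estimate: a flask has gone one minus 0.5 raised to the count of the way to its plateau, which gave 95.7% for cedar. Alder counted 1.44, or 63.1% of the way, so if I took theta's last reading of 31.9% as the plateau, my estimate for alder was 20.1%. Yet the count measures distance and not height: eta and theta changed partner and temperature together, so their like plateaus may be two effects cancelling, and one number was not enough.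

The forecast named ash as leader, with larch at 32%, ash at 32.5%, alder at 17% and cedar at 30%, holding that “the plateau is nearly independent of temperature”; my alder estimate stood higher than its figure.

The flasks gave larch 24.8%, ash 10.7%, alder 28.5% and cedar 40.4%, so cedar led.

    reagent + partner → second intermediate (k = 110 M⁻¹ s⁻¹, Ea = 36.0 kJ mol⁻¹)
    partner → decomposed reagent (k = 0.0290 s⁻¹, Ea = 91.0 kJ mol⁻¹)
    substrate + reagent → open intermediate (k = 450 M⁻¹ s⁻¹, Ea = 40.0 kJ mol⁻¹)
    open intermediate + second intermediate → target (k = 61.0 M⁻¹ s⁻¹, Ea = 37.0 kJ mol⁻¹)
    reagent ⇌ dormant form (K = 0.460, k = 0.0170 s⁻¹, Ea = 88.0 kJ mol⁻¹, ΔH = −41.0 kJ mol⁻¹)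
    (constants at 50 °C)

Cedar stood at 91.8% of the 44.0% it showed after 80.0 min, against my 95.7%, and alder at 53.4% of the 53.4% it showed after the same time, against my 63.1%. The neighbouring flask, cedar repeated at 35 °C, counted 2.27 half-times, or 79.3% of the way. It held 35.3% of target at 8.00 min, with 0.0332 mM of second intermediate still present, an amount equal to 16.6% of the substrate charged, and since the scheme pairs second intermediate one to one with open intermediate to give target, I added the two amounts, of which target made up 68.0%.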